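**Plan**

- Retrosynthesis: the C2–aryl bond is cut first (catalytic asymmetric 1,4-arylation of a chromone). The C2=C3 unsaturation is then taken back to a chroman-4-one. Last, the pyranone ring is cut at two bonds, O1–C8a and C4–C4a, which leaves an aryne and oxetan-2-one.
- Enabling feature: in the benzopyranone the acyl carbon C4 and the ether oxygen O1 sit on the adjacent arene carbons C4a and C8a, so the arene is formally inserted into the acyl–oxygen bond of a C3 lactone. The C5 oxygen next to C4a polarises the aryne so that O1 goes to C8a (beside the C8 prenyl group) and the acyl carbon to C4a.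
- Forward order: symmetric 3,5-dimethoxyphenol → carbamate → two directed ortho-metalations (silyl, then prenyl) → 2-silylaryl triflate. The four-membered lactone ring (O1, C2, C3, C4) is then enlarged to the six-membered pyranone by taking up the two aryne carbons, followed by dehydrogenation, aryl addition and 5-O-demethylation.
- Stereochemistry: the single stereocentre C2 (S) is set by catalyst control in the Rh-catalysed conjugate addition of the arylboronic acid to the achiral chromone.

Key step: step 6

Assumption: the sense of induction of the (S)-bisphosphine in step 8 is taken over from cyclic enones; the ligand antipode meant is the one that gives the 2S product.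

**Route**

Step 1
Reactants: 1 3,5-dimethoxyphenol
Product: 2 3,5-dimethoxyphenyl N,N-diethylcarbamate
Conditions: Et2NCOCl, K2CO3, MeCN, reflux
Reagents that add atoms: N,N-diethylcarbamoyl chloride, CCN(CC)C(=O)Cl
Why: O-carbamoylation of the phenoxide (acyl substitution) installs the strongest oxygen-based directing group for the two ortho-metalations that follow.

Step 2
Reactants: 2 3,5-dimethoxyphenyl N,N-diethylcarbamate
Product: 4 3,5-dimethoxy-2-(trimethylsilyl)phenyl N,N-diethylcarbamate, via aryllithium 3 (not isolated)
Conditions: s-BuLi, TMEDA, THF, −78 °C; then Me3SiCl, −78 °C → rt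
Reagents that add atoms: chlorotrimethylsilane, C[Si](C)(C)Cl
Why: directed ortho-metalation (Snieckus) in which the carbamate and the flanking methoxy group cooperate to direct the base to C2, the two ortho sites being equivalent by symmetry, and the silyl quench at −78 °C should outrun the anionic ortho-Fries shift.

Step 3
Reactants: 4 3,5-dimethoxy-2-(trimethylsilyl)phenyl N,N-diethylcarbamate; 5 prenyl bromide (1-bromo-3-methylbut-2-ene)
Product: 7 3,5-dimethoxy-2-(3-methylbut-2-en-1-yl)-6-(trimethylsilyl)phenyl N,N-diethylcarbamate, via aryllithium 6 (not isolated)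
Conditions: s-BuLi, TMEDA, THF, −78 °C; then CuBr·SMe2 (10 mol %), 5, −78 → −40 °C
Reagents that add atoms: none
Why: a second directed ortho-metalation at the only remaining carbamate-flanked site followed by copper-catalysed SN2 allylation, the silyl group having been introduced first so that no acidic benzylic-allylic CH2 is present during a lithiation.

Step 4
Reactants: 7 3,5-dimethoxy-2-(3-methylbut-2-en-1-yl)-6-(trimethylsilyl)phenyl N,N-diethylcarbamate
Product: 8 3,5-dimethoxy-2-(3-methylbut-2-en-1-yl)-6-(trimethylsilyl)phenol
Conditions: LiAlH4, THF, 0 °C → reflux; Rochelle salt work-up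
Reagents that add atoms: none
Why: hydride cleavage of the aryl carbamate (acyl substitution, then reduction of the formamide) should free the hindered phenol under non-acidic conditions that spare the aryl–Si bond and the ortho-prenylphenol, which acid would cyclise to a chroman.

Step 5
Reactants: 8 3,5-dimethoxy-2-(3-methylbut-2-en-1-yl)-6-(trimethylsilyl)phenol
Product: 9 3,5-dimethoxy-2-(3-methylbut-2-en-1-yl)-6-(trimethylsilyl)phenyl trifluoromethanesulfonate
Conditions: Tf2O, pyridine, CH2Cl2, −20 → 0 °C
Reagents that add atoms: trifluoromethanesulfonic anhydride, O=S(=O)(OS(=O)(=O)C(F)(F)F)C(F)(F)F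
Why: O-triflation of the phenol gives the Kobayashi-type 2-silylaryl triflate, the fluoride-triggered aryne precursor.

Step 6
Reactants: 9 3,5-dimethoxy-2-(3-methylbut-2-en-1-yl)-6-(trimethylsilyl)phenyl trifluoromethanesulfonate; 10 oxetan-2-one (β-propiolactone)
Product: 12 5,7-dimethoxy-8-(3-methylbut-2-en-1-yl)chroman-4-one, via aryne 11 (not isolated)
Conditions: CsF (3 equiv), 10 (5 equiv), MeCN/toluene, 40 °C, slow addition of 9
Reagents that add atoms: none
Why: Proposed new method: fluoride-induced 1,2-elimination of 9 gives aryne 11, whose carbon remote from the OMe-bearing neighbour is attacked by the ring oxygen of the strained lactone; the aryl anion formed next to OMe adds to the adjacent lactone carbonyl through a four-membered transition state and the tetrahedral intermediate collapses with cleavage of the acyl–O bond, so that the two aryne carbons are inserted into the O1–C4 bond and the four-membered ring becomes the six-membered pyranone (a 4 → 6 ring enlargement by insertion, not a cyclisation of a chain). The closest known reaction types are the insertion of arynes into the N–C(O) bond of cyclic ureas and β-lactams, which are two-atom ring expansions, and into the C–O bond of carboxylic acids, which with acrylic acids leads to chroman-4-ones. Should fluoride open the lactone first, the 3-fluoropropanoate formed would enter the known carboxylate C–O insertion and the resulting 2-hydroxyaryl ketone would close by 6-exo-tet displacement or by elimination and 6-endo-trig oxa-Michael addition, so both channels should converge on 12. No stereocentre is formed. The step needs regioselective capture of an unsymmetrical aryne, secured by the inductively withdrawing OMe group beside one aryne carbon (attack at the distal carbon places the negative charge next to OMe, which puts O1 on C8a beside the prenyl group and the acyl carbon on C4a beside OMe), and chemoselectivity over the ene reaction of the aryne with the prenyl double bond, secured by keeping the aryne concentration low in an excess of lactone.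

Step 7
Reactants: 12 5,7-dimethoxy-8-(3-methylbut-2-en-1-yl)chroman-4-one
Product: 14 5,7-dimethoxy-8-(3-methylbut-2-en-1-yl)-4H-chromen-4-one, via silyl enol ether 13 (not isolated)
Conditions: Me3SiOTf, Et3N, CH2Cl2, 0 °C; then Pd(OAc)2 (1.05 equiv), MeCN, rt
Reagents that add atoms: none
Why: Saegusa–Ito oxidation in which the silyl enol ether hands its enolate to Pd(II) and β-hydride elimination gives the chromone, C3 being the only enolisable position and the trisubstituted prenyl olefin a poor ligand for Pd(II) at room temperature.

Step 8
Reactants: 14 5,7-dimethoxy-8-(3-methylbut-2-en-1-yl)-4H-chromen-4-one; 15 (4-methoxyphenyl)boronic acid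
Product: 16 (2S)-5,7-dimethoxy-2-(4-methoxyphenyl)-8-(3-methylbut-2-en-1-yl)chroman-4-one
Conditions: [Rh(OH)(cod)]2 (3 mol %), (S)-MeO-F12-BIPHEP [2,2'-bis{bis(3,4,5-trifluorophenyl)phosphino}-6,6'-dimethoxybiphenyl] (7 mol %), 15 (2 equiv), toluene/H2O 10:1, 40 °C
Reagents that add atoms: none
Why: Hayashi–Miyaura reaction in which the aryl–Rh(I) species carbometalates the C2=C3 bond and water protonates the rhodium enolate, the C2 stereocentre being set by catalyst control (aryl delivery to the enone face that gives 2S) under neutral conditions that should avoid retro-oxa-Michael opening.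

Step 9
Reactants: 16 (2S)-5,7-dimethoxy-2-(4-methoxyphenyl)-8-(3-methylbut-2-en-1-yl)chroman-4-one
Product: 17 flowerine, (2S)-5-hydroxy-7-methoxy-2-(4-methoxyphenyl)-8-(3-methylbut-2-en-1-yl)chroman-4-one
Conditions: BCl3 (1.2 equiv), CH2Cl2, −78 → −20 °C; cold H2O quench
Reagents that add atoms: none
Why: chelation-controlled ether cleavage in which boron bridges the C4 carbonyl and the peri 5-OMe oxygen so that chloride should demethylate only this ether, while low temperature and a cold quench are meant to protect the prenyl olefin and the C2 stereocentre.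

**Compound list**

1 | 3,5-dimethoxyphenol | COc1cc(O)cc(OC)c1 | starting material
2 | 3,5-dimethoxyphenyl N,N-diethylcarbamate | CCN(CC)C(=O)Oc1cc(OC)cc(OC)c1 | intermediate
3 | 2-(diethylcarbamoyloxy)-4,6-dimethoxyphenyllithium | [Li]c1c(OC)cc(OC)cc1OC(=O)N(CC)CC | intermediate
4 | 3,5-dimethoxy-2-(trimethylsilyl)phenyl N,N-diethylcarbamate | CCN(CC)C(=O)Oc1cc(OC)cc(OC)c1[Si](C)(C)C | intermediate
5 | prenyl bromide (1-bromo-3-methylbut-2-ene) | CC(C)=CCBr | starting material
6 | 2-(diethylcarbamoyloxy)-4,6-dimethoxy-3-(trimethylsilyl)phenyllithium | [Li]c1c(OC)cc(OC)c([Si](C)(C)C)c1OC(=O)N(CC)CC | intermediate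
7 | 3,5-dimethoxy-2-(3-methylbut-2-en-1-yl)-6-(trimethylsilyl)phenyl N,N-diethylcarbamate | CCN(CC)C(=O)Oc1c(CC=C(C)C)c(OC)cc(OC)c1[Si](C)(C)C | intermediate
8 | 3,5-dimethoxy-2-(3-methylbut-2-en-1-yl)-6-(trimethylsilyl)phenol | COc1cc(OC)c([Si](C)(C)C)c(O)c1CC=C(C)C | intermediate
9 | 3,5-dimethoxy-2-(3-methylbut-2-en-1-yl)-6-(trimethylsilyl)phenyl trifluoromethanesulfonate | COc1cc(OC)c([Si](C)(C)C)c(OS(=O)(=O)C(F)(F)F)c1CC=C(C)C | intermediate
10 | oxetan-2-one (β-propiolactone) | O=C1CCO1 | starting material
11 | 4,6-dimethoxy-3-(3-methylbut-2-en-1-yl)benzyne (1,2-didehydrobenzene) | COC1=CC(OC)=C(CC=C(C)C)C#C1 | intermediate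
12 | 5,7-dimethoxy-8-(3-methylbut-2-en-1-yl)chroman-4-one | COc1cc(OC)c(CC=C(C)C)c2OCCC(=O)c12 | intermediate
13 | 5,7-dimethoxy-8-(3-methylbut-2-en-1-yl)-4-(trimethylsilyloxy)-2H-chromene | COc1cc(OC)c(CC=C(C)C)c2OCC=C(O[Si](C)(C)C)c12 | intermediate
14 | 5,7-dimethoxy-8-(3-methylbut-2-en-1-yl)-4H-chromen-4-one | COc1cc(OC)c(CC=C(C)C)c2OC=CC(=O)c12 | intermediate
15 | (4-methoxyphenyl)boronic acid | COc1ccc(B(O)O)cc1 | starting material
16 | (2S)-5,7-dimethoxy-2-(4-methoxyphenyl)-8-(3-methylbut-2-en-1-yl)chroman-4-one | COc1ccc([C@@H]2CC(=O)c3c(OC)cc(OC)c(CC=C(C)C)c3O2)cc1 | intermediate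
17 | flowerine, (2S)-5-hydroxy-7-methoxy-2-(4-methoxyphenyl)-8-(3-methylbut-2-en-1-yl)chroman-4-one | COc1ccc([C@@H]2CC(=O)c3c(O)cc(OC)c(CC=C(C)C)c3O2)cc1 | target

**Step count**

Total steps: 9. Longest linear sequence: 9 steps (1 → 17).

**Steps most likely to fail**

1. Step 6 (proposed new method). The lactone oxygen may capture the aryne too slowly, so that fluoride-induced opening and oligomerisation of the lactone and the ene reaction of the aryne with the prenyl double bond consume both partners. The fallback uses known chemistry with an acyclic acid in place of the lactone. Starting from 9, the aryne is generated with CsF in THF at elevated temperature in the presence of acrylic acid. Insertion of the aryne into the C–O bond of the carboxylic acid should give 1-[2-hydroxy-4,6-dimethoxy-3-(3-methylbut-2-en-1-yl)phenyl]prop-2-en-1-one F1, which closes by intramolecular oxa-Michael addition and rejoins the route at 12.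

2. Step 8. Carbometalation of the electron-rich, 5,8-disubstituted chromone may be slow, so that protodeboronation of the boronic acid, opening of the rhodium enolate to the chalcone, or poor facial discrimination lowers conversion or enantiomeric purity. The fallback is resolution instead of asymmetric addition. Starting from 14, copper-catalysed conjugate addition of 4-methoxyphenylmagnesium bromide (Me3SiCl, THF, −78 °C) should give racemic 5,7-dimethoxy-2-(4-methoxyphenyl)-8-(3-methylbut-2-en-1-yl)chroman-4-one F2. Kinetic resolution by Noyori–Ikariya transfer hydrogenation (Rh or Ru–TsDPEN, HCO2H/Et3N, catalyst antipode chosen to reduce the 2R enantiomer) should convert the unwanted half into (2R,4R)-5,7-dimethoxy-2-(4-methoxyphenyl)-8-(3-methylbut-2-en-1-yl)chroman-4-ol F3. The 2S ketone is left behind and rejoins the route at 16.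

3. Step 9. The boron chelate may ionise the p-methoxybenzylic O1–C2 bond (ring opening to the chalcone and re-closure), which would erode the enantiomeric purity, and HCl may add to the prenyl double bond. The fallback moves the demethylation in front of the stereo-setting step and carries a MOM group through it. Starting from 14, BCl3 should give 5-hydroxy-7-methoxy-8-(3-methylbut-2-en-1-yl)-4H-chromen-4-one F4. MOMCl/NaH then gives 7-methoxy-5-(methoxymethoxy)-8-(3-methylbut-2-en-1-yl)-4H-chromen-4-one F5. The Rh-catalysed arylation of step 8 should give (2S)-7-methoxy-5-(methoxymethoxy)-2-(4-methoxyphenyl)-8-(3-methylbut-2-en-1-yl)chroman-4-one F6. HCl in MeOH at room temperature removes the MOM group and the sequence ends at 17.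

**Further compounds**

F1 | step 6 | 1-[2-hydroxy-4,6-dimethoxy-3-(3-methylbut-2-en-1-yl)phenyl]prop-2-en-1-one | C=CC(=O)c1c(O)c(CC=C(C)C)c(OC)cc1OC
F2 | step 8 | rac-5,7-dimethoxy-2-(4-methoxyphenyl)-8-(3-methylbut-2-en-1-yl)chroman-4-one | COc1ccc(C2CC(=O)c3c(OC)cc(OC)c(CC=C(C)C)c3O2)cc1
F3 | step 8 | (2R,4R)-5,7-dimethoxy-2-(4-methoxyphenyl)-8-(3-methylbut-2-en-1-yl)chroman-4-ol | COc1ccc([C@H]2C[C@@H](O)c3c(OC)cc(OC)c(CC=C(C)C)c3O2)cc1
F4 | step 9 | 5-hydroxy-7-methoxy-8-(3-methylbut-2-en-1-yl)-4H-chromen-4-one | COc1cc(O)c2C(=O)C=COc2c1CC=C(C)C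
F5 | step 9 | 7-methoxy-5-(methoxymethoxy)-8-(3-methylbut-2-en-1-yl)-4H-chromen-4-one | COCOc1cc(OC)c(CC=C(C)C)c2OC=CC(=O)c12
F6 | step 9 | (2S)-7-methoxy-5-(methoxymethoxy)-2-(4-methoxyphenyl)-8-(3-methylbut-2-en-1-yl)chroman-4-one | COc1ccc([C@@H]2CC(=O)c3c(OCOC)cc(OC)c(CC=C(C)C)c3O2)cc1
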